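(The data were computed for an exercise; scatter was added.)

Start from a ratio: the selectivity factor s, the logarithm of the fraction of left-handed substrate left over the same logarithm for right-handed substrate, each fraction taken on its own charge. If both hands meet the same catalyst and reagent at each moment and none crosses over, s holds however the catalyst fares, so you work with fractions left, not fractions made.

| flask | left-handed substrate | right-handed substrate | reagent | free catalyst | racemization catalyst | added ligand | impurity | remark | time |
|---|---|---|---|---|---|---|---|---|---|
| grey | 0.35 M | 0.35 M | 1.05 M | 3.5 mM | 0.70 mM | 1.4 mM | 0.11 mM | run made earlier |  |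
| green | 0.35 M | 0.35 M | 1.05 M | 14 mM | 0.70 mM | 1.4 mM | 0.11 mM | run made earlier |  |
| flask | 0.35 M | 0.35 M | 1.05 M | 7.0 mM | 0.70 mM | 1.4 mM | 0.11 mM |  | 10 h |

| run | time / h | left-handed product / % | right-handed product / % |
|---|---|---|---|
| grey | 0.333 | 1.2 | 0 |
| grey | 1.00 | 0.2 | 0.8 |
| grey | 1.50 | 0.9 | 0 |
| grey | 2.50 | 1.1 | 0.5 |
| grey | 4.00 | 2.4 | 0.6 |
| grey | 5.00 | 2.1 | 1.1 |
| grey | 6.00 | 3.0 | 1.4 |
| green | 0.500 | 1.4 | 1.2 |
| green | 0.667 | 1.4 | 0 |
| green | 1.00 | 1.5 | 0.6 |
| green | 1.50 | 3.5 | 1.1 |
| green | 2.50 | 3.9 | 1.6 |
| green | 4.00 | 5.4 | 2.9 |
| green | 6.00 | 7.1 | 3.7 |

(scatter of a reading: 0.5 percentage points)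

- free catalyst is single-handed; left-handed substrate and right-handed substrate are mirror images of each other, charged as a racemate, each of them at the stated concentration
- an excess is below zero if the other one leads

1. excess of left-handed product over right-handed product in the product at 1.0 h
2. excess of left-handed product over right-handed product in the product at 10 h
3. part of the left-handed substrate and right-handed substrate charged together that has reacted at 10 h

Each hand is half the charge, so a product reading p leaves a fraction 1 − 2p. Pooling the logarithms from the last readings of both earlier runs gives 2.04, your ratio of logarithms of fractions left. Early on, products form in the ratio s, so you expect an excess in the flask at 1.0 h of (s − 1)/(s + 1) = 34.3%.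

For the amount, let L be minus the logarithm of the fraction of right-handed substrate left. At 6.00 h, the green run reads 0.0769 and the grey run 0.0284. Their geometric mean, stretched in a straight line to 10 h, gives 0.0779, so this first estimate for the flask is 11.1% reacted.

The straight line is the weak link, since it assumes the catalyst lasts. The green run has 4.00 times the catalyst of the grey run, yet its L is 2.71 times as large. So suppose free catalyst dies in pairs: L then grows as ln(1 + u), with u proportional to loading times time. Choosing u = 0.5 for the grey run at 6.00 h gives a ratio of 2.71, so u is read from that noisy ratio and not tested by it. Scaled from the green run, your estimate of L for the flask at 10 h is 0.0686. That leaves 93.4% of the right-handed substrate and 86.9% of the left-handed, so 9.86% has reacted, at an excess of 32.7%.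

The forecast, saying “The selectivity is about 2”, gave excesses of 34% at 1.0 h and 33% at 10 h, with 10.8% reacted, a reacted part above yours. The flask gives 33.7%, 32.4% and 9.77%, in the same order.

    reagent + free catalyst + left-handed substrate → free catalyst + left-handed product (k = 7.50 × 10⁻⁴ L² mol⁻² s⁻¹)
    reagent + free catalyst + right-handed substrate → free catalyst + right-handed product (k = 3.70 × 10⁻⁴ L² mol⁻² s⁻¹)
    left-handed substrate + racemization catalyst ⇌ right-handed substrate + racemization catalyst, rate k3*[racemization catalyst]*[left-handed substrate] forward; the back reaction follows from the equilibrium constant (k = 0.0170 L mol⁻¹ s⁻¹)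
    racemization catalyst + added ligand ⇌ idle complex, settled at all times (K = 2.60 × 10⁵ L mol⁻¹)
    racemization catalyst + impurity → spent catalyst A (k = 15.0 L mol⁻¹ s⁻¹)
    2 free catalyst → spent catalyst B (k = 0.00170 L mol⁻¹ s⁻¹)

At 10.0 h the flask keeps 87% of its charged left-handed substrate and 93% of its charged right-handed substrate, a ratio of logarithms of 2.02. Racemization, set aside above, does not show in the flask's reacted part, and the idle complex there holds 86.6% of the racemization catalyst charged at 10.0 h. Now take the neighbouring flask, with 1.8 M of reagent in place of 1.05 M. Both product steps are first order in reagent, so L scales to 0.118, which leaves 88.9% of the right-handed substrate and, through s, 78.6% of the left-handed. That neighbouring flask holds 89% and 79% at 10.0 h, with 16.1% reacted.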